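**Retrosynthetic overview**

1. Numbering: C1 methyl-bearing fusion carbon, C2/C3 the CH2 groups of cyclopentane ring A, C4 isopropyl carbinol, C5 fusion CH, C6 ester carbinol, C7 CH2, C8 methyl carbinol, C9 secondary carbinol, C10 CH2 of cycloheptane ring B.
2. The route rests on the 1,3-relation of the C6 carbinol and the methyl-bearing C8 in ring B: a C6 aldehyde and an isopropenyl unit C7=C8, carried trans on ring A at C5 and C1, are joined at C6–C7 by a carbonyl-ene reaction. This closes ring B last and leaves a C8 methylene that becomes the methyl carbinol (epoxide, hydride) before C6 acylation and deprotection.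
3. Ring A is closed earlier at C3–C4 by rhodium-catalysed hydroacylation of a 4-pentenal; C4 is completed by isopropylcerium addition anti to the C5 side chain.
4. C1 and C5 are set on a temporary δ-lactone (O–C6(=O)–C5=C1–C10–C9): vinyl-copper addition anti to the C9 isopropenyl group, then orthoformate capture anti to the vinyl group. The lactone comes from methacrolein by asymmetric methallylboration (C9), acryloylation and ring-closing metathesis.
5. Order of ring formation: temporary lactone, ring A, ring B.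

Key step: step 11

Remark: (S)-TRIP (3,3'-bis(2,4,6-triisopropylphenyl)-1,1'-binaphthyl-2,2'-diyl hydrogen phosphate) is assumed to give the (S)-carbinol, by analogy with its sense for aryl and alkenyl aldehydes; if the sense is opposite, the (R)-acid is used.

**Route**

Step 1
Reactants: 1 2-methylprop-2-enal (methacrolein); 2 2-methylallylboronic acid pinacol ester
Product: 4 (S)-2,5-dimethylhexa-1,5-dien-3-ol, via pinacol borate ester 3 (not isolated)
Conditions: (S)-TRIP (5 mol%), toluene, −30 °C; aq. NaHCO3 work-up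
Reagents that add atoms: none
Why: Chiral phosphoric acid-catalysed allylboration of an aldehyde through a closed six-membered chair transition state; the (S)-acid should direct the methallyl group to the face that gives the (S)-configured C9 carbinol, the only stereocentre in the route set by a chiral reagent.

Step 2
Reactants: 4 (S)-2,5-dimethylhexa-1,5-dien-3-ol; 5 acryloyl chloride
Product: 6 (S)-2,5-dimethylhexa-1,5-dien-3-yl prop-2-enoate
Conditions: Et3N, DMAP (cat.), CH2Cl2, 0 °C
Reagents that add atoms: none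
Why: DMAP-catalysed O-acylation of a secondary alcohol with an acid chloride; C9 is not touched.

Step 3
Reactants: 6 (S)-2,5-dimethylhexa-1,5-dien-3-yl prop-2-enoate
Product: 7 (S)-4-methyl-6-(prop-1-en-2-yl)-5,6-dihydro-2H-pyran-2-one
Conditions: second-generation Grubbs catalyst RuCl2(H2IMes)(PCy3)(=CHPh) (5 mol%), CH2Cl2 (5 mM), 40 °C
Reagents that add atoms: none
Why: Ring-closing metathesis of the acrylate with the homoallylic 1,1-disubstituted alkene closes the six-membered unsaturated lactone with loss of ethene; closure onto the isopropenyl group would give a five-membered butenolide and is expected to be much slower.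

Step 4
Reactants: 7 (S)-4-methyl-6-(prop-1-en-2-yl)-5,6-dihydro-2H-pyran-2-one; 8 vinylmagnesium bromide; 9 trimethyl orthoformate
Product: 11 (3R,4S,6S)-3-(dimethoxymethyl)-4-ethenyl-4-methyl-6-(prop-1-en-2-yl)oxan-2-one, via silyl ketene acetal 10 (not isolated)
Conditions: CuBr·SMe2 (10 mol%), Me3SiCl, HMPA, THF, −78 °C; solvent exchange below 0 °C; then HC(OMe)3, Me3SiOTf (10 mol%), CH2Cl2, −78 °C
Reagents that add atoms: chlorotrimethylsilane, C[Si](C)(C)Cl (its silyl group is carried only by intermediate 10)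
Why: Copper-catalysed, silyl chloride-accelerated conjugate addition delivers the vinyl group (C2–C3) axially to C1 anti to the pseudo-equatorial C9 isopropenyl group, and the silyl ketene acetal then undergoes a Mukaiyama-type alkylation by the dimethoxycarbenium ion anti to the now axial vinyl group, which sets C5 with its new carbon (C4) trans to vinyl and cis to the methyl group.

Step 5
Reactants: 11 (3R,4S,6S)-3-(dimethoxymethyl)-4-ethenyl-4-methyl-6-(prop-1-en-2-yl)oxan-2-one
Product: 12 (2S,3S,5S)-2-(dimethoxymethyl)-3-ethenyl-3,6-dimethylhept-6-ene-1,5-diol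
Conditions: LiAlH4, THF, 0 °C; aq. potassium sodium tartrate work-up
Reagents that add atoms: none
Why: Hydride reduction of the lactone to the primary C6 and secondary C9 alcohols; the acetal and both alkenes are inert, and C5 is no longer α to a carbonyl group, so its configuration is fixed.

Step 6
Reactants: 12 (2S,3S,5S)-2-(dimethoxymethyl)-3-ethenyl-3,6-dimethylhept-6-ene-1,5-diol
Product: 15 (2S,3S,5S)-3-ethenyl-3,6-dimethyl-5-(triethylsilyloxy)-2-[(triethylsilyloxy)methyl]hept-6-enal, via bis(triethylsilyl) ether acetal 13 (not isolated), via lutidinium N,O-acetal salt 14 (not isolated)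
Conditions: Et3SiOTf (5 equiv), 2,6-lutidine, CH2Cl2, −78 → 0 °C; then H2O, 0 °C
Reagents that add atoms: triethylsilyl trifluoromethanesulfonate, CC[Si](CC)(CC)OS(=O)(=O)C(F)(F)F; 2,6-lutidine, Cc1cccc(C)n1 (carried only by intermediate 14); water, O
Why: The silyl triflate/lutidine pair first silylates both hydroxyl groups and then converts the dimethyl acetal into a pyridinium N,O-acetal that water hydrolyses to the aldehyde (silylation followed by chemoselective non-acidic acetal cleavage), leaving silyl ethers and the α-stereocentre C5 untouched.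

Step 7
Reactants: 15 (2S,3S,5S)-3-ethenyl-3,6-dimethyl-5-(triethylsilyloxy)-2-[(triethylsilyloxy)methyl]hept-6-enal
Product: 16 (2S,3R)-3-methyl-3-[(2S)-3-methyl-2-(triethylsilyloxy)but-3-en-1-yl]-2-[(triethylsilyloxy)methyl]cyclopentan-1-one
Conditions: [Rh(nbd)(dppe)]BF4 (5 mol%, activated with H2), CH2Cl2, rt
Reagents that add atoms: none
Why: Intramolecular hydroacylation of a 4-pentenal at cationic monovalent rhodium (C–H oxidative addition, insertion of the vinyl group, reductive elimination) forms the C3–C4 bond and the cyclopentanone of ring A; the quaternary C1 favours closure and no stereocentre is touched.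

Step 8
Reactants: 16 (2S,3R)-3-methyl-3-[(2S)-3-methyl-2-(triethylsilyloxy)but-3-en-1-yl]-2-[(triethylsilyloxy)methyl]cyclopentan-1-one; 17 isopropylmagnesium chloride
Product: 18 (1R,2S,3R)-3-methyl-3-[(2S)-3-methyl-2-(triethylsilyloxy)but-3-en-1-yl]-1-(propan-2-yl)-2-[(triethylsilyloxy)methyl]cyclopentan-1-ol
Conditions: CeCl3 (dried), THF, −78 °C
Reagents that add atoms: none
Why: Organocerium 1,2-addition, chosen because the weakly basic reagent suppresses enolisation, β-elimination of the β-siloxy ketone and β-hydride reduction; the isopropyl group enters the C4 carbonyl anti to the adjacent C5 siloxymethyl group, so the C4 oxygen ends cis to C6 and to the C1 methyl group.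

Step 9
Reactants: 18 (1R,2S,3R)-3-methyl-3-[(2S)-3-methyl-2-(triethylsilyloxy)but-3-en-1-yl]-1-(propan-2-yl)-2-[(triethylsilyloxy)methyl]cyclopentan-1-ol
Product: 19 C4 triethylsilyl ether of 18 (tris(triethylsilyl) ether)
Conditions: Et3SiOTf, 2,6-lutidine, CH2Cl2, −78 → 0 °C
Reagents that add atoms: triethylsilyl trifluoromethanesulfonate, CC[Si](CC)(CC)OS(=O)(=O)C(F)(F)F
Why: Silylation of the hindered tertiary alcohol with a silyl triflate, needed to block retro-aldol cleavage of the later β-hydroxy aldehyde and to leave C6 as the only free hydroxyl after ring closure.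

Step 10
Reactants: 19 C4 triethylsilyl ether of 18
Product: 20 (1R,2R,5R)-2-methyl-2-[(2S)-3-methyl-2-(triethylsilyloxy)but-3-en-1-yl]-5-(propan-2-yl)-5-(triethylsilyloxy)cyclopentane-1-carbaldehyde
Conditions: (COCl)2, DMSO, CH2Cl2, −78 → −40 °C; then Et3N, −78 → 0 °C
Reagents that add atoms: none
Why: Swern oxidation with in situ cleavage of a primary triethylsilyl ether: the chlorosulfonium salt desilylates only the unhindered primary ether and oxidises it to the aldehyde while the secondary and tertiary silyl ethers stay; the base is added cold to avoid epimerisation at C5 or loss of the C4 siloxy group.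

Step 11
Reactants: 20 (1R,2R,5R)-2-methyl-2-[(2S)-3-methyl-2-(triethylsilyloxy)but-3-en-1-yl]-5-(propan-2-yl)-5-(triethylsilyloxy)cyclopentane-1-carbaldehyde
Product: 21 (3R,3aS,4S,7S,8aR)-8a-methyl-6-methylidene-3-(propan-2-yl)-3,7-bis(triethylsilyloxy)decahydroazulen-4-ol
Conditions: Me2AlCl (3 equiv), CH2Cl2, −78 → −20 °C; aq. NaHCO3
Reagents that add atoms: none
Why: Me2AlCl binds the C6 aldehyde oxygen, the terminal alkene carbon C7 adds to C6 while an allylic hydrogen of the C8 methyl passes to oxygen through a six-membered array, and the aluminium alkoxide then loses methane, which removes the proton source for Prins-type side paths. The closest known reaction is the Lewis acid-promoted type 2 intramolecular carbonyl-ene cyclisation that gives 3-methylenecycloalkanols, seven-membered ones included. Ring B closes as a seven-membered ring that is exo with respect to the carbonyl group and endo with respect to the alkene, so C7 and C8 both end inside the ring and the double bond moves to the exocyclic position on C8. The new stereocentre C6 is set by a chair-like transition state built on the trans-disposed anchors C5 and C1 of ring A, with the aluminium-bound oxygen pseudo-equatorial, giving the (6S) alcohol cis to H5. The step needs hydrogen transfer from the methyl group and not from C9, which the electron-withdrawing siloxy group on C9 and its position inside the tether should secure, and it needs the trans relation at C5/C1 fixed in step 4.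

Step 12
Reactants: 21 (3R,3aS,4S,7S,8aR)-8a-methyl-6-methylidene-3-(propan-2-yl)-3,7-bis(triethylsilyloxy)decahydroazulen-4-ol
Product: 22 C6 trimethylsilyl ether of 21
Conditions: Me3SiOTf, 2,6-lutidine, CH2Cl2, −78 °C
Reagents that add atoms: trimethylsilyl trifluoromethanesulfonate, C[Si](C)(C)OS(=O)(=O)C(F)(F)F
Why: Silylation of the C6 hydroxyl so that it cannot direct the peracid to its own face in step 13 and does not become an alkoxide (silyl migration from C4) in step 14.

Step 13
Reactants: 22 C6 trimethylsilyl ether of 21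
Product: 23 C8 spiro-epoxide of 22, (8R), oxirane oxygen trans to the C9 oxygen
Conditions: mCPBA, NaHCO3, CH2Cl2, 0 °C
Reagents that add atoms: 3-chloroperoxybenzoic acid, OOC(=O)c1cccc(Cl)c1
Why: Prilezhaev epoxidation of the exocyclic C8 methylene; the peracid should approach from the face opposite to the allylic C9 siloxy group and the C6 siloxy group, which places the oxirane oxygen trans to the C9 oxygen.

Step 14
Reactants: 23 C8 spiro-epoxide of 22
Product: 25 (3R,3aS,4S,6S,7S,8aR)-6,8a-dimethyl-3-(propan-2-yl)-3,7-bis(triethylsilyloxy)decahydroazulene-4,6-diol, via trimethylsilyl ether carbinol 24 (not isolated)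
Conditions: LiEt3BH, THF, 0 °C → rt; then K2CO3, MeOH, 0 °C
Reagents that add atoms: none
Why: The borohydride opens the oxirane by SN2 attack at its unsubstituted carbon, turning it into the C8 methyl group and leaving the tertiary hydroxyl with the configuration fixed in step 13; methanolysis then removes only the labile trimethylsilyl ether.

Step 15
Reactants: 25 (3R,3aS,4S,6S,7S,8aR)-6,8a-dimethyl-3-(propan-2-yl)-3,7-bis(triethylsilyloxy)decahydroazulene-4,6-diol; 26 4-(benzyloxy)benzoyl chloride
Product: 27 (3R,3aS,4S,6S,7S,8aR)-6-hydroxy-6,8a-dimethyl-3-(propan-2-yl)-3,7-bis(triethylsilyloxy)decahydroazulen-4-yl 4-(benzyloxy)benzoate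
Conditions: Et3N, DMAP, CH2Cl2, rt → 40 °C
Reagents that add atoms: none
Why: DMAP-catalysed acylation; only the secondary C6 hydroxyl reacts, since the tertiary C8 hydroxyl is unreactive and C4 and C9 are silylated.

Step 16
Reactants: 27 (3R,3aS,4S,6S,7S,8aR)-6-hydroxy-6,8a-dimethyl-3-(propan-2-yl)-3,7-bis(triethylsilyloxy)decahydroazulen-4-yl 4-(benzyloxy)benzoate
Product: 28 (3R,3aS,4S,6S,7S,8aR)-3,6,7-trihydroxy-6,8a-dimethyl-3-(propan-2-yl)decahydroazulen-4-yl 4-(benzyloxy)benzoate
Conditions: HF·pyridine, pyridine, THF, 0 °C → rt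
Reagents that add atoms: none
Why: Fluoride-mediated cleavage of both triethylsilyl ethers under buffered conditions that should neither hydrolyse nor shift the aryl ester.

Step 17
Reactants: 28 (3R,3aS,4S,6S,7S,8aR)-3,6,7-trihydroxy-6,8a-dimethyl-3-(propan-2-yl)decahydroazulen-4-yl 4-(benzyloxy)benzoate
Product: 29 (3R,3aS,4S,6S,7S,8aR)-3,6,7-trihydroxy-6,8a-dimethyl-3-(propan-2-yl)decahydroazulen-4-yl 4-hydroxybenzoate (CNP0197754.1)
Conditions: H2 (1 atm), Pd/C, EtOAc, rt
Reagents that add atoms: none
Why: Hydrogenolysis of the benzyl aryl ether over palladium; no alkene remains and the benzoate ester is stable.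

**Compound list**

1 | 2-methylprop-2-enal (methacrolein) | CC(=C)C=O | starting material
2 | 2-methylallylboronic acid pinacol ester | CC(=C)CB1OC(C)(C)C(C)(C)O1 | starting material
3 | (S)-2-[(2,5-dimethylhexa-1,5-dien-3-yl)oxy]-4,4,5,5-tetramethyl-1,3,2-dioxaborolane (not isolated) | C=C(C)C[C@H](OB1OC(C)(C)C(C)(C)O1)C(C)=C | intermediate
4 | (S)-2,5-dimethylhexa-1,5-dien-3-ol | C=C(C)C[C@H](O)C(C)=C | intermediate
5 | acryloyl chloride | C=CC(Cl)=O | starting material
6 | (S)-2,5-dimethylhexa-1,5-dien-3-yl prop-2-enoate | C=C(C)C[C@H](OC(=O)C=C)C(C)=C | intermediate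
7 | (S)-4-methyl-6-(prop-1-en-2-yl)-5,6-dihydro-2H-pyran-2-one | CC1=CC(=O)O[C@@H](C1)C(C)=C | intermediate
8 | vinylmagnesium bromide | C=C[Mg]Br | starting material
9 | trimethyl orthoformate | COC(OC)OC | starting material
10 | (4S,6S)-4-ethenyl-4-methyl-6-(prop-1-en-2-yl)-2-(trimethylsilyloxy)-5,6-dihydro-4H-pyran (not isolated) | C=C[C@]1(C)C[C@@H](C(C)=C)OC(O[Si](C)(C)C)=C1 | intermediate
11 | (3R,4S,6S)-3-(dimethoxymethyl)-4-ethenyl-4-methyl-6-(prop-1-en-2-yl)oxan-2-one | C=C[C@]1(C)C[C@@H](C(C)=C)OC(=O)[C@H]1C(OC)OC | intermediate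
12 | (2S,3S,5S)-2-(dimethoxymethyl)-3-ethenyl-3,6-dimethylhept-6-ene-1,5-diol | C=C[C@](C)(C[C@H](O)C(C)=C)[C@@H](CO)C(OC)OC | intermediate
13 | bis(triethylsilyl) ether of 12 (not isolated) | C=C[C@](C)(C[C@H](O[Si](CC)(CC)CC)C(C)=C)[C@@H](CO[Si](CC)(CC)CC)C(OC)OC | intermediate
14 | 2,6-dimethylpyridinium N,O-acetal triflate formed from 13 by exchange of one methoxy group (not isolated; N,O-acetal carbon as a mixture) | C=C[C@](C)(C[C@H](O[Si](CC)(CC)CC)C(C)=C)[C@@H](CO[Si](CC)(CC)CC)C(OC)[n+]1c(C)cccc1C.[O-]S(=O)(=O)C(F)(F)F | intermediate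
15 | (2S,3S,5S)-3-ethenyl-3,6-dimethyl-5-(triethylsilyloxy)-2-[(triethylsilyloxy)methyl]hept-6-enal | C=C[C@](C)(C[C@H](O[Si](CC)(CC)CC)C(C)=C)[C@@H](CO[Si](CC)(CC)CC)C=O | intermediate
16 | (2S,3R)-3-methyl-3-[(2S)-3-methyl-2-(triethylsilyloxy)but-3-en-1-yl]-2-[(triethylsilyloxy)methyl]cyclopentan-1-one | O=C1CC[C@](C)(C[C@H](O[Si](CC)(CC)CC)C(C)=C)[C@H]1CO[Si](CC)(CC)CC | intermediate
17 | isopropylmagnesium chloride | CC(C)[Mg]Cl | starting material
18 | (1R,2S,3R)-3-methyl-3-[(2S)-3-methyl-2-(triethylsilyloxy)but-3-en-1-yl]-1-(propan-2-yl)-2-[(triethylsilyloxy)methyl]cyclopentan-1-ol | CC(C)[C@]1(O)CC[C@](C)(C[C@H](O[Si](CC)(CC)CC)C(C)=C)[C@H]1CO[Si](CC)(CC)CC | intermediate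
19 | C4 triethylsilyl ether of 18 (tris(triethylsilyl) ether) | CC(C)[C@]1(O[Si](CC)(CC)CC)CC[C@](C)(C[C@H](O[Si](CC)(CC)CC)C(C)=C)[C@H]1CO[Si](CC)(CC)CC | intermediate
20 | (1R,2R,5R)-2-methyl-2-[(2S)-3-methyl-2-(triethylsilyloxy)but-3-en-1-yl]-5-(propan-2-yl)-5-(triethylsilyloxy)cyclopentane-1-carbaldehyde | CC(C)[C@]1(O[Si](CC)(CC)CC)CC[C@](C)(C[C@H](O[Si](CC)(CC)CC)C(C)=C)[C@H]1C=O | intermediate
21 | (3R,3aS,4S,7S,8aR)-8a-methyl-6-methylidene-3-(propan-2-yl)-3,7-bis(triethylsilyloxy)decahydroazulen-4-ol | CC(C)[C@]1(O[Si](CC)(CC)CC)CC[C@]2(C)C[C@H](O[Si](CC)(CC)CC)C(=C)C[C@H](O)[C@H]21 | intermediate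
22 | C6 trimethylsilyl ether of 21 | CC(C)[C@]1(O[Si](CC)(CC)CC)CC[C@]2(C)C[C@H](O[Si](CC)(CC)CC)C(=C)C[C@H](O[Si](C)(C)C)[C@H]21 | intermediate
23 | C8 spiro-epoxide of 22, (8R), oxirane oxygen trans to the C9 oxygen | CC(C)[C@]1(O[Si](CC)(CC)CC)CC[C@]2(C)C[C@H](O[Si](CC)(CC)CC)[C@@]3(OC3)C[C@H](O[Si](C)(C)C)[C@H]21 | intermediate
24 | C8 methyl carbinol (8S) from 23, C6 still as trimethylsilyl ether (not isolated) | CC(C)[C@]1(O[Si](CC)(CC)CC)CC[C@]2(C)C[C@H](O[Si](CC)(CC)CC)[C@@](C)(O)C[C@H](O[Si](C)(C)C)[C@H]21 | intermediate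
25 | (3R,3aS,4S,6S,7S,8aR)-6,8a-dimethyl-3-(propan-2-yl)-3,7-bis(triethylsilyloxy)decahydroazulene-4,6-diol | CC(C)[C@]1(O[Si](CC)(CC)CC)CC[C@]2(C)C[C@H](O[Si](CC)(CC)CC)[C@@](C)(O)C[C@H](O)[C@H]21 | intermediate
26 | 4-(benzyloxy)benzoyl chloride | O=C(Cl)c1ccc(OCc2ccccc2)cc1 | starting material
27 | (3R,3aS,4S,6S,7S,8aR)-6-hydroxy-6,8a-dimethyl-3-(propan-2-yl)-3,7-bis(triethylsilyloxy)decahydroazulen-4-yl 4-(benzyloxy)benzoate | CC(C)[C@]1(O[Si](CC)(CC)CC)CC[C@]2(C)C[C@H](O[Si](CC)(CC)CC)[C@@](C)(O)C[C@H](OC(=O)c3ccc(OCc4ccccc4)cc3)[C@H]21 | intermediate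
28 | (3R,3aS,4S,6S,7S,8aR)-3,6,7-trihydroxy-6,8a-dimethyl-3-(propan-2-yl)decahydroazulen-4-yl 4-(benzyloxy)benzoate | CC(C)[C@]1(O)CC[C@]2(C)C[C@H](O)[C@@](C)(O)C[C@H](OC(=O)c3ccc(OCc4ccccc4)cc3)[C@H]21 | intermediate
29 | (3R,3aS,4S,6S,7S,8aR)-3,6,7-trihydroxy-6,8a-dimethyl-3-(propan-2-yl)decahydroazulen-4-yl 4-hydroxybenzoate | CC(C)[C@]1(O)CC[C@]2(C)C[C@H](O)[C@@](C)(O)C[C@H](OC(=O)c3ccc(O)cc3)[C@H]21 | target

**Step count**

Total: 17 steps. Longest linear sequence: 17 steps (1 → 29).

**Steps most likely to fail**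

Step 11 (carbonyl-ene closure of ring B). The allylic siloxy group on C9 lowers the nucleophilicity of the alkene, so closure may stall while the Lewis acid instead promotes loss of the C4 siloxy group β to the aldehyde, or hydrogen may be taken from C9 rather than from the methyl group. The fallback forms the same C6–C7 bond by an intramolecular Nozaki–Hiyama allylation; it sets out from 19 and returns at 21. The isopropenyl group of 19 is chlorinated with allylic transposition (Ca(OCl)2, CO2, CH2Cl2/H2O) to give the 2-(chloromethyl)allyl tris(triethylsilyl) ether F1. Swern oxidation as in step 10 then gives the chloro aldehyde F2. CrCl2 with LiI in THF converts the allylic chloride into an allylchromium species that adds through its γ-carbon C7 to the C6 aldehyde and should give 21 with the exocyclic C8 methylene.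

Step 4 (conjugate addition and orthoformate capture). Addition to the β,β-disubstituted lactone may be slow, the ketene acetal 10 may rearrange ([3,3] shift onto the isopropenyl group) if it warms, or capture next to the new quaternary carbon may be incomplete or poorly face-selective. The fallback separates the two events and uses an enolate alkylation; it sets out from 7 and returns at 15. The conjugate addition is run as in step 4 and quenched with aq. NH4Cl to give (4R,6S)-4-ethenyl-4-methyl-6-(prop-1-en-2-yl)oxan-2-one F3. Its lithium enolate (LiN(i-Pr)2, THF, −78 °C) is alkylated with benzyl chloromethyl ether anti to the axial vinyl group to give (3R,4S,6S)-3-[(benzyloxy)methyl]-4-ethenyl-4-methyl-6-(prop-1-en-2-yl)oxan-2-one F4. LiAlH4 gives (2S,3S,5S)-2-[(benzyloxy)methyl]-3-ethenyl-3,6-dimethylhept-6-ene-1,5-diol F5, and Et3SiOTf/2,6-lutidine gives the bis(triethylsilyl) ether of the benzyl ether diol F6. Lithium 4,4'-di-tert-butylbiphenylide (THF, −78 °C) removes the benzyl group to give (2R,3S,5S)-3-ethenyl-3,6-dimethyl-5-(triethylsilyloxy)-2-[(triethylsilyloxy)methyl]hept-6-en-1-ol F7, and Dess–Martin periodinane (NaHCO3, CH2Cl2) oxidises it to 15.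

Step 13 (epoxidation of the C8 methylene). Facial selectivity on the flexible seven-membered ring may be poor or reversed. The fallback forms the oxirane by carbon delivery instead of oxygen delivery; it sets out from 22 and returns at 23. Ozonolysis of 22 (O3, CH2Cl2, −78 °C; PPh3) gives (3R,3aS,4S,7S,8aR)-8a-methyl-3-(propan-2-yl)-3,7-bis(triethylsilyloxy)-4-(trimethylsilyloxy)octahydroazulen-6(1H)-one F8. A Corey–Chaykovsky reaction with dimethylsulfonium methylide (Me3S+ I−, KN(SiMe3)2, THF, −20 °C) then delivers the methylene carbon from the less hindered face. This is the opposite sense to oxygen delivery by the peracid, so if the peracid prefers the siloxy face, the ylide should give 23 as the major isomer.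

**Further compounds**

F1 | step 11 | chloromethyl analogue of 19, side chain (2S)-3-(chloromethyl)-2-(triethylsilyloxy)but-3-en-1-yl | CC(C)[C@]1(O[Si](CC)(CC)CC)CC[C@](C)(C[C@H](O[Si](CC)(CC)CC)C(CCl)=C)[C@H]1CO[Si](CC)(CC)CC
F2 | step 11 | chloromethyl analogue of aldehyde 20 | CC(C)[C@]1(O[Si](CC)(CC)CC)CC[C@](C)(C[C@H](O[Si](CC)(CC)CC)C(CCl)=C)[C@H]1C=O
F3 | step 4 | (4R,6S)-4-ethenyl-4-methyl-6-(prop-1-en-2-yl)oxan-2-one | C=C[C@]1(C)C[C@@H](C(C)=C)OC(=O)C1
F4 | step 4 | (3R,4S,6S)-3-[(benzyloxy)methyl]-4-ethenyl-4-methyl-6-(prop-1-en-2-yl)oxan-2-one | C=C[C@]1(C)C[C@@H](C(C)=C)OC(=O)[C@H]1COCc1ccccc1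
F5 | step 4 | (2S,3S,5S)-2-[(benzyloxy)methyl]-3-ethenyl-3,6-dimethylhept-6-ene-1,5-diol | C=C[C@](C)(C[C@H](O)C(C)=C)[C@@H](CO)COCc1ccccc1
F6 | step 4 | bis(triethylsilyl) ether of F5 | C=C[C@](C)(C[C@H](O[Si](CC)(CC)CC)C(C)=C)[C@@H](CO[Si](CC)(CC)CC)COCc1ccccc1
F7 | step 4 | (2R,3S,5S)-3-ethenyl-3,6-dimethyl-5-(triethylsilyloxy)-2-[(triethylsilyloxy)methyl]hept-6-en-1-ol | C=C[C@](C)(C[C@H](O[Si](CC)(CC)CC)C(C)=C)[C@@H](CO[Si](CC)(CC)CC)CO
F8 | step 13 | (3R,3aS,4S,7S,8aR)-8a-methyl-3-(propan-2-yl)-3,7-bis(triethylsilyloxy)-4-(trimethylsilyloxy)octahydroazulen-6(1H)-one | CC(C)[C@]1(O[Si](CC)(CC)CC)CC[C@]2(C)C[C@H](O[Si](CC)(CC)CC)C(=O)C[C@H](O[Si](C)(C)C)[C@H]21
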